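The ten-membered carbocycle is hidden in a cis-fused decalin: the Z C1=C10 and E C4=C5 alkenes that flank C2–C3 are read as the hydrolysed form of a C1(10),C2,C4-triene silyl enol ether, the valence isomer of a ring A 2-silyloxycyclohexa-1,3-diene joined to ring B through C5–C10. One photochemical conrotatory 6π opening cuts that bond, merges rings A and B into the cyclodecane and sets both alkene geometries. The precursor is a cis-fused siloxydiene whose trans-fused lactone locks ring B; it already carries the lactone methylene and the C9 ester, so that only enol ether hydrolysis, C2 reduction and one desilylation follow.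

Key step: step 15

Conventions: ring carbons keep the target numbering C1–C10 throughout (ring A = C1–C5 and C10, ring B = C5–C10 in the bicyclic compounds); C11–C13 are the lactone carbons, C14 the methyl on C10, C15 the methyl on C4. α/β follow the usual eudesmane drawing (C14 methyl β).

Assumption: the (R)-BINOL titanium Lewis acid of step 2 is taken to shield the quinone face that leads to 4; if a first run shows the opposite sense, the (S)-ligand is used with no other change.

Remark: 5 and 6 are C7-epimer mixtures and 13 and 14 are C11-epimer mixtures; these centres become sp2 in steps 5 and 8.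

Step 1
Reactants: 1 (E)-pent-3-en-2-one
Product: 2 (E)-2-(triisopropylsilyloxy)penta-1,3-diene
Conditions: i-Pr3SiOTf, Et3N, Et2O, 0 °C
Reagents that add atoms: triisopropylsilyl triflate, CC(C)[Si](OS(=O)(=O)C(F)(F)F)(C(C)C)C(C)C
Why: Soft enolisation (silyl triflate/amine enol silylation) at the methyl ketone CH3 should give the cross-conjugated 2-silyloxydiene with the E alkene untouched; no stereocentre is formed.

Step 2
Reactants: 2 (E)-2-(triisopropylsilyloxy)penta-1,3-diene; 3 2-methoxy-5-methyl-1,4-benzoquinone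
Product: 4 cis-fused adduct, 7-methoxy-4α,10β-dimethyl-2-(triisopropylsilyloxy)-5βH-decalin-2,7-diene-6,9-dione (target numbering)
Conditions: (R)-BINOL (12 mol %), TiCl2(Oi-Pr)2 (10 mol %), 4 Å molecular sieves, toluene, −30 °C
Reagents that add atoms: none
Why: Lewis-acid-catalysed endo Diels–Alder reaction: two-point binding of titanium to the methoxy oxygen and the adjacent carbonyl (future C6=O) makes the methyl-bearing carbon (future C10) the electrophilic terminus, which joins the nucleophilic CH2 terminus of the diene; the methoxy-bearing alkene does not react; suprafacial endo addition sets C4, C5 and C10 relative to each other (cis fusion), and the BINOL ligand sets their absolute sense.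

Step 3
Reactants: 4 cis-fused enedione adduct
Product: 5 7ξ-methoxy-4α,10β-dimethyl-2-(triisopropylsilyloxy)-5βH-decal-2-ene-6,9-dione
Conditions: Zn dust, AcOH–THF (1:5), 0 °C, short contact; filtration, NaHCO3 wash
Reagents that add atoms: none
Why: Zinc/acetic acid two-electron reduction of an ene-1,4-dione to the saturated dione; the non-basic, brief conditions should leave the C5–H next to the C6 ketone, and therefore the cis fusion, intact, and C7 forms as an epimer mixture that is removed in step 5.

Step 4
Reactants: 5 7ξ-methoxy-6,9-dione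
Product: 6 6α-hydroxy-7ξ-methoxy-4α,10β-dimethyl-2-(triisopropylsilyloxy)-5βH-decal-2-en-9-one
Conditions: LiBH(s-Bu)3 (1.0 equiv), THF, −78 °C; aq. NH4Cl
Reagents that add atoms: none
Why: Bulky-hydride ketone reduction: the C6 ketone (activated by its α-methoxy group, less hindered than C9 beside the quaternary C10) should react first, and hydride enters from the open β face (face of H-5 and CH3-14) because ring A carbon C1 sits axially over the α face, giving the 6α-alcohol cis to ring A.

Step 5
Reactants: 6 6α-hydroxy-7ξ-methoxy-9-ketone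
Product: 7 6α-hydroxy-4α,10β-dimethyl-2-(triisopropylsilyloxy)-5βH-decalin-2,7-dien-9-one
Conditions: DBU, CH2Cl2, 0 °C to rt
Reagents that add atoms: none
Why: E1cB β-elimination of methanol through the C9 enolate converts both C7 epimers into one 4-hydroxy enone; no stereocentre is α to a carbonyl any more (C10 is quaternary), so the base cannot scramble the ring fusion.

Step 6
Reactants: 7 6α-hydroxy-Δ7-9-ketone; 8 1-methoxy-1-(trimethylsilyloxy)ethene
Product: 11 13-nor-9-oxo-2-(triisopropylsilyloxy)-4βH,5βH,7αH-eudesm-2-en-12,6α-olide, via bis-silylated Michael adduct 9 (not isolated), via hydroxy keto ester 10 (not isolated)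
Conditions: 8 (3 equiv), MeCN, 50 °C; then K2CO3, MeOH, 0 °C; then PPTS (cat.), toluene, 70 °C
Reagents that add atoms: none
Why: Mukaiyama–Michael addition (one equivalent of 8 first silylates O-6): the ketene acetal attacks C7 anti to the pseudoaxial 6α-silyloxy group on the open β face, so the C7–C11 bond is β (H-7 α) and trans to O-6; mild methanolysis frees the alcohol and the C9 ketone, and acid-catalysed lactonisation closes the trans-fused γ-lactone.

Step 7
Reactants: 11 9-keto lactone
Product: 12 9β-hydroxy-13-nor-2-(triisopropylsilyloxy)-4βH,5βH,7αH-eudesm-2-en-12,6α-olide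
Conditions: SmI2 (2.5 equiv), THF–H2O, 0 °C
Reagents that add atoms: none
Why: Single-electron (dissolving-metal type) ketone reduction gives the thermodynamic carbinol: in the chair locked by the trans lactone the 9β-hydroxyl is equatorial, whereas the 9α epimer would be axial and syn to the axial C4 (hydride reagents would give that epimer by equatorial attack); the γ-lactone and the silyl enol ether are inert to these conditions.

Step 8
Reactants: 12 9β-hydroxy lactone
Product: 15 9β-hydroxy-2-(triisopropylsilyloxy)-4βH,5βH-eudesma-2,11(13)-dien-12,6α-olide, via Mannich base 13 (not isolated), via methiodide 14 (not isolated)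
Conditions: LiN(i-Pr)2 (2.3 equiv), THF, −78 °C; CH2=NMe2+ I−, −78 °C to rt; then MeI, MeOH, rt; then NaHCO3 (aq), CH2Cl2
Reagents that add atoms: dimethyl(methylidene)ammonium iodide, C=[N+](C)C.[I-]
Why: Mannich aminomethylation of the lactone enolate (the C9 alkoxide is a spectator), N-quaternisation and Hofmann-type β-elimination install the α-methylene lactone on the robust decalin; C11 becomes sp2, so no stereocentre results.

Step 9
Reactants: 15 α-methylene lactone silyl enol ether
Product: 16 9β-hydroxy-2-oxo-5βH-eudesma-3,11(13)-dien-12,6α-olide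
Conditions: Pd(OAc)2 (1.2 equiv), DMSO, 45 °C
Reagents that add atoms: none
Why: Saegusa–Ito oxidation of the Diels–Alder-derived silyl enol ether: the palladium enolate at C3 can lose a β-hydrogen only from C4, giving the 3-en-2-one regiospecifically and erasing the C4 stereocentre.

Step 10
Reactants: 17 but-2-yn-1-ol
Product: 18 (Z)-2-(tributylstannyl)but-2-en-1-ol
Conditions: Bu3SnH, [(C5Me5)RuCl]4 (2 mol %), CH2Cl2, rt
Reagents that add atoms: tributyltin hydride, CCCC[SnH](CCCC)CCCC
Why: Ruthenium-catalysed trans-hydrostannation of a propargylic alcohol: H and Sn add anti and the hydroxyl–chloride hydrogen bond steers tin to the carbon next to CH2OH, which fixes the alkene geometry (CH3 cis to tin, later cis to the carboxyl).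

Step 11
Reactants: 18 (Z)-2-(tributylstannyl)but-2-en-1-ol
Product: 19 (Z)-tert-butyldimethyl{[2-(tributylstannyl)but-2-en-1-yl]oxy}silane
Conditions: t-BuMe2SiCl, imidazole, CH2Cl2, 0 °C to rt
Reagents that add atoms: tert-butyldimethylsilyl chloride, CC(C)(C)[Si](C)(C)Cl
Why: Standard imidazole-mediated silylation of a primary alcohol; the alkenylstannane is untouched.

Step 12
Reactants: 19 silyl-protected alkenylstannane
Product: 21 (Z)-2-[(tert-butyldimethylsilyloxy)methyl]but-2-enoic acid, via alkenyllithium 20 (not isolated)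
Conditions: n-BuLi, THF, −78 °C; then CO2, −78 °C; cold 0.5 M HCl to pH 3
Reagents that add atoms: carbon dioxide, O=C=O
Why: Tin–lithium exchange and carboxylation both proceed with retention at the sp2 carbon, so the Z acid (CH3 cis to CO2H) should result; the alkenyllithium is kept at −78 °C to avoid silyl migration or elimination.

Step 13
Reactants: 16 9β-hydroxy enone lactone; 21 (Z)-2-[(tert-butyldimethylsilyloxy)methyl]but-2-enoic acid
Product: 23 9β-{(Z)-2-[(tert-butyldimethylsilyloxy)methyl]but-2-enoyloxy}-2-oxo-5βH-eudesma-3,11(13)-dien-12,6α-olide, via mixed anhydride 22 (not isolated)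
Conditions: 21, 2,4,6-Cl3C6H2COCl, Et3N, toluene, rt; then 16, toluene, 75 °C
Reagents that add atoms: none
Why: Yamaguchi esterification through the mixed anhydride, run without a nucleophilic amine catalyst so that the Z enoate is not isomerised by conjugate addition; the equatorial C9 alcohol attacks the unhindered enoyl carbonyl and no stereocentre changes.

Step 14
Reactants: 23 C9 ester enone
Product: 25 2-(tert-butyldimethylsilyloxy)-9β-{(Z)-2-[(tert-butyldimethylsilyloxy)methyl]but-2-enoyloxy}-5βH-eudesma-1,3,11(13)-trien-12,6α-olide, via lithium dienolate 24 (not isolated)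
Conditions: LiN(SiMe3)2 (1.05 equiv), THF, −78 °C; then t-BuMe2SiOTf, −78 °C; Et3N, pentane work-up
Reagents that add atoms: tert-butyldimethylsilyl triflate, CC(C)(C)[Si](C)(C)OS(=O)(=O)C(F)(F)F
Why: Kinetic α′-deprotonation of the enone at C1 and O-silylation give the cross-conjugated 2-silyloxy-1,3-diene; the γ-hydrogen at C5 is not touched, so the cis fusion survives, and the methylenated lactone has no α-hydrogen to compete.

Step 15
Reactants: 25 cis-fused 2-silyloxy-1,3-diene
Product: 26 (1(10)Z,4E)-2-(tert-butyldimethylsilyloxy)-9β-{(Z)-2-[(tert-butyldimethylsilyloxy)methyl]but-2-enoyloxy}germacra-1(10),2,4,11(13)-tetraen-12,6α-olide (C2=C3 cis in the ring)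
Conditions: hν (300 nm lamps, Pyrex), degassed pentane–THF, −78 °C, partial conversion; solution used cold in step 16
Reagents that add atoms: none
Why: Excitation of the ring A 2-silyloxycyclohexa-1,3-diene triggers conrotatory 6π electrocyclic cleavage of the C5–C10 σ bond, the reaction type by which ring-fused cyclohexa-1,3-dienes open to medium-ring trienes (provitamin D to previtamin D type). No ring is closed by bond formation: the ten-membered carbocycle appears because the bond shared by rings A and B is cut, leaving C1=C10, C4=C5 and the shifted C2=C3 enol ether in one ring. No stereocentre is created and C6, C7 and C9 are untouched; the stereochemical outcome is the geometry of the two new alkenes. Because the fusion is cis, conrotation must turn one ring B bond inward and the other outward, which gives one Z and one E alkene. The needed torquoselectivity (C10–C9 inward for 1(10)Z, C5–C6 outward for 4E) rests on the trans-fused lactone, which allows a single ring B chair in which the C10–C9 bond is pseudoaxial and the C5–C6 bond pseudoequatorial on the diene ring, so that the least-motion conrotation continuing the ground-state diene helicity turns the pseudoaxial bond inward. Low temperature and immediate hydrolysis guard against thermal reclosure, [1,7]-hydrogen shift and over-irradiation, and the enoate and methylene lactone do not absorb near 300 nm.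

Step 16
Reactants: 26 triene silyl enol ether
Product: 27 (1(10)Z,4E)-9β-{(Z)-2-[(tert-butyldimethylsilyloxy)methyl]but-2-enoyloxy}-2-oxogermacra-1(10),4,11(13)-trien-12,6α-olide
Conditions: Bu4NF–AcOH (1:1), THF, −78 °C; pH 7 buffer
Reagents that add atoms: none
Why: Buffered fluoride cleavage of the silyl enol ether with kinetic α-protonation at C3 gives the C2 ketone with C3 as CH2 and both ring alkenes in place, which removes the triene and stops reclosure; the primary alkyl silyl ether reacts far more slowly at this temperature.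

Step 17
Reactants: 27 C2 ketone
Product: 28 (2R,1(10)Z,4E)-9β-{(Z)-2-[(tert-butyldimethylsilyloxy)methyl]but-2-enoyloxy}-2-hydroxygermacra-1(10),4,11(13)-trien-12,6α-olide
Conditions: (S)-2-methyl-CBS-oxazaborolidine (0.5 equiv), catecholborane, toluene, −78 °C; pH 7 buffer
Reagents that add atoms: none
Why: Corey–Bakshi–Shibata reduction: with the alkenyl branch (C1=C10) as the larger ketone substituent the (S)-catalyst should deliver hydride to the face that gives the 2R carbinol, by 1,2-reduction that spares the methylene lactone and the enoate.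

Step 18
Reactants: 28 side-chain silyl ether
Product: 29 CNP0273961.1, (2R,1(10)Z,4E)-2-hydroxy-9β-[(Z)-2-(hydroxymethyl)but-2-enoyloxy]germacra-1(10),4,11(13)-trien-12,6α-olide
Conditions: HF·pyridine, pyridine, THF, 0 °C
Reagents that add atoms: none
Why: Buffered fluoride desilylation of the primary allylic silyl ether; the near-neutral medium should avoid transannular cyclisation of the 1(10),4-diene, acyl migration and addition to the methylene lactone.

Compound list
1 | (E)-pent-3-en-2-one | C/C=C/C(C)=O | starting material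
2 | (E)-2-(triisopropylsilyloxy)penta-1,3-diene | C=C(O[Si](C(C)C)(C(C)C)C(C)C)/C=C/C | intermediate
3 | 2-methoxy-5-methyl-1,4-benzoquinone | COC1=CC(=O)C(C)=CC1=O | starting material
4 | 7-methoxy-4α,10β-dimethyl-2-(triisopropylsilyloxy)-5βH-decalin-2,7-diene-6,9-dione | C[C@]12CC(O[Si](C(C)C)(C(C)C)C(C)C)=C[C@@H](C)[C@H]1C(=O)C(OC)=CC2=O | intermediate
5 | 7ξ-methoxy-4α,10β-dimethyl-2-(triisopropylsilyloxy)-5βH-decal-2-ene-6,9-dione (C7 epimers) | C[C@]12CC(O[Si](C(C)C)(C(C)C)C(C)C)=C[C@@H](C)[C@H]1C(=O)C(OC)CC2=O | intermediate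
6 | 6α-hydroxy-7ξ-methoxy-4α,10β-dimethyl-2-(triisopropylsilyloxy)-5βH-decal-2-en-9-one (C7 epimers) | C[C@]12CC(O[Si](C(C)C)(C(C)C)C(C)C)=C[C@@H](C)[C@H]1[C@@H](O)C(OC)CC2=O | intermediate
7 | 6α-hydroxy-4α,10β-dimethyl-2-(triisopropylsilyloxy)-5βH-decalin-2,7-dien-9-one | C[C@]12CC(O[Si](C(C)C)(C(C)C)C(C)C)=C[C@@H](C)[C@H]1[C@@H](O)C=CC2=O | intermediate
8 | 1-methoxy-1-(trimethylsilyloxy)ethene | C=C(OC)O[Si](C)(C)C | starting material
9 | methyl [4α,10β-dimethyl-2-(triisopropylsilyloxy)-6α,9-bis(trimethylsilyloxy)-5βH-decalin-2,8-dien-7β-yl]acetate | C[C@]12CC(O[Si](C(C)C)(C(C)C)C(C)C)=C[C@@H](C)[C@H]1[C@@H](O[Si](C)(C)C)[C@H](CC(=O)OC)C=C2O[Si](C)(C)C | intermediate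
10 | methyl [6α-hydroxy-4α,10β-dimethyl-9-oxo-2-(triisopropylsilyloxy)-5βH-decal-2-en-7β-yl]acetate | C[C@]12CC(O[Si](C(C)C)(C(C)C)C(C)C)=C[C@@H](C)[C@H]1[C@@H](O)[C@H](CC(=O)OC)CC2=O | intermediate
11 | 13-nor-9-oxo-2-(triisopropylsilyloxy)-4βH,5βH,7αH-eudesm-2-en-12,6α-olide | C[C@]12CC(O[Si](C(C)C)(C(C)C)C(C)C)=C[C@@H](C)[C@H]1[C@H]3OC(=O)C[C@@H]3CC2=O | intermediate
12 | 9β-hydroxy-13-nor-2-(triisopropylsilyloxy)-4βH,5βH,7αH-eudesm-2-en-12,6α-olide | C[C@]12CC(O[Si](C(C)C)(C(C)C)C(C)C)=C[C@@H](C)[C@H]1[C@H]3OC(=O)C[C@@H]3C[C@@H]2O | intermediate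
13 | 13-(dimethylamino)-9β-hydroxy-2-(triisopropylsilyloxy)-4βH,5βH,7αH-eudesm-2-en-12,6α-olide (C11 epimers) | C[C@]12CC(O[Si](C(C)C)(C(C)C)C(C)C)=C[C@@H](C)[C@H]1[C@H]3OC(=O)C(CN(C)C)[C@@H]3C[C@@H]2O | intermediate
14 | N-methyl iodide of 13 (13-trimethylammonio lactone iodide, C11 epimers) | C[C@]12CC(O[Si](C(C)C)(C(C)C)C(C)C)=C[C@@H](C)[C@H]1[C@H]3OC(=O)C(C[N+](C)(C)C)[C@@H]3C[C@@H]2O.[I-] | intermediate
15 | 9β-hydroxy-2-(triisopropylsilyloxy)-4βH,5βH-eudesma-2,11(13)-dien-12,6α-olide | C[C@]12CC(O[Si](C(C)C)(C(C)C)C(C)C)=C[C@@H](C)[C@H]1[C@H]3OC(=O)C(=C)[C@@H]3C[C@@H]2O | intermediate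
16 | 9β-hydroxy-2-oxo-5βH-eudesma-3,11(13)-dien-12,6α-olide | C[C@]12CC(=O)C=C(C)[C@H]1[C@H]3OC(=O)C(=C)[C@@H]3C[C@@H]2O | intermediate
17 | but-2-yn-1-ol | CC#CCO | starting material
18 | (Z)-2-(tributylstannyl)but-2-en-1-ol | C/C=C(/CO)[Sn](CCCC)(CCCC)CCCC | intermediate
19 | (Z)-tert-butyldimethyl{[2-(tributylstannyl)but-2-en-1-yl]oxy}silane | C/C=C(/CO[Si](C)(C)C(C)(C)C)[Sn](CCCC)(CCCC)CCCC | intermediate
20 | (E)-[1-(tert-butyldimethylsilyloxy)but-2-en-2-yl]lithium | C/C=C(/CO[Si](C)(C)C(C)(C)C)[Li] | intermediate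
21 | (Z)-2-[(tert-butyldimethylsilyloxy)methyl]but-2-enoic acid | C/C=C(/CO[Si](C)(C)C(C)(C)C)C(=O)O | intermediate
22 | mixed anhydride of 21 with 2,4,6-trichlorobenzoic acid | C/C=C(/CO[Si](C)(C)C(C)(C)C)C(=O)OC(=O)c1c(Cl)cc(Cl)cc1Cl | intermediate
23 | 9β-{(Z)-2-[(tert-butyldimethylsilyloxy)methyl]but-2-enoyloxy}-2-oxo-5βH-eudesma-3,11(13)-dien-12,6α-olide | C[C@]12CC(=O)C=C(C)[C@H]1[C@H]3OC(=O)C(=C)[C@@H]3C[C@@H]2OC(=O)/C(=C\C)CO[Si](C)(C)C(C)(C)C | intermediate
24 | lithium 1,3-dien-2-olate of 23 | C[C@]12C=C([O-])C=C(C)[C@H]1[C@H]3OC(=O)C(=C)[C@@H]3C[C@@H]2OC(=O)/C(=C\C)CO[Si](C)(C)C(C)(C)C.[Li+] | intermediate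
25 | 2-(tert-butyldimethylsilyloxy)-9β-{(Z)-2-[(tert-butyldimethylsilyloxy)methyl]but-2-enoyloxy}-5βH-eudesma-1,3,11(13)-trien-12,6α-olide | C[C@]12C=C(O[Si](C)(C)C(C)(C)C)C=C(C)[C@H]1[C@H]3OC(=O)C(=C)[C@@H]3C[C@@H]2OC(=O)/C(=C\C)CO[Si](C)(C)C(C)(C)C | intermediate
26 | (1(10)Z,4E)-2-(tert-butyldimethylsilyloxy)-9β-{(Z)-2-[(tert-butyldimethylsilyloxy)methyl]but-2-enoyloxy}germacra-1(10),2,4,11(13)-tetraen-12,6α-olide (C2=C3 cis in the ring) | C=C1C(=O)O[C@@H]2/C=C(\C)/C=C(O[Si](C)(C)C(C)(C)C)\C=C(\C)[C@@H](OC(=O)/C(=C\C)CO[Si](C)(C)C(C)(C)C)C[C@@H]12 | intermediate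
27 | (1(10)Z,4E)-9β-{(Z)-2-[(tert-butyldimethylsilyloxy)methyl]but-2-enoyloxy}-2-oxogermacra-1(10),4,11(13)-trien-12,6α-olide | C=C1C(=O)O[C@@H]2/C=C(\C)CC(=O)/C=C(/C)[C@@H](OC(=O)/C(=C\C)CO[Si](C)(C)C(C)(C)C)C[C@@H]12 | intermediate
28 | (2R,1(10)Z,4E)-9β-{(Z)-2-[(tert-butyldimethylsilyloxy)methyl]but-2-enoyloxy}-2-hydroxygermacra-1(10),4,11(13)-trien-12,6α-olide | C=C1C(=O)O[C@@H]2/C=C(\C)C[C@@H](O)/C=C(/C)[C@@H](OC(=O)/C(=C\C)CO[Si](C)(C)C(C)(C)C)C[C@@H]12 | intermediate
29 | CNP0273961.1, (2R,1(10)Z,4E)-2-hydroxy-9β-[(Z)-2-(hydroxymethyl)but-2-enoyloxy]germacra-1(10),4,11(13)-trien-12,6α-olide | C=C1C(=O)O[C@@H]2/C=C(\C)C[C@@H](O)/C=C(/C)[C@@H](OC(=O)/C(=C\C)CO)C[C@@H]12 | target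

Total step count: 18. Longest linear sequence: 15 steps (steps 1–9 and 13–18); steps 10–12 make the side-chain acid.

Steps most likely to fail

1. Step 15. The excited diene may open with the other conrotatory sense, or be diverted by the C9 enoate and the methylene lactone (energy transfer, scrambling of the side-chain geometry, intramolecular trapping), and the triene may reclose or isomerise further before it is trapped. Fallback, which takes a leaner chromophore through the opening and acylates afterwards, all by known chemistry: it sets out from 16 and returns at 27. The C9 hydroxyl of 16 is silylated (Et3SiCl, imidazole) to the 9β-triethylsilyl ether enone F1. Kinetic enolisation and silylation as in step 14 give the 2-(tert-butyldimethylsilyloxy)-1,3-diene F2. Irradiation as in step 15 should give the (1(10)Z,4E)-triene silyl enol ether F3. HF·pyridine in THF at −40 °C removes both the enol silyl group and the triethylsilyl group to give the 9β-hydroxy-2-oxo-dienolide F4. F4 is esterified with the mixed anhydride 22 (from 21) at the now allylic, less hindered C9 hydroxyl, which gives 27. This fallback removes the risks that come from the enoate but does not change the sense of conrotation; a wrong sense would need a diastereomeric precursor.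

2. Step 2. Enantioface control by the titanium complex may be poor, for example through an uncatalysed background reaction, single-point binding that changes the regiochemistry, or loss of the silyl group from the diene. Fallback by thermal cycloaddition and enzymatic resolution: it sets out from 2 and 3 and returns at 7. Uncatalysed cycloaddition in toluene at 60 °C, whose regiochemistry is inherent in the methoxyquinone, should give racemic adduct, that is 4 together with its enantiomer ent-4 F5. Steps 3 to 5 are run on the racemate, passing through ent-5 F6 and ent-6 F7 to the racemic hydroxy enone containing ent-7 F8. Lipase-catalysed acetylation (Burkholderia cepacia lipase or Candida antarctica lipase B, chosen in a screen; vinyl acetate, t-BuOMe) should convert the unwanted enantiomer into ent-7 acetate F9, and unreacted 7 is separated and enters step 6.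

3. Step 17. Facial selectivity at C2 may be poor, because the conformation of the ten-membered dienone rather than the catalyst may decide which face the hydride takes. Fallback by substrate-controlled reduction and inversion: it sets out from 27 and returns at 28. Luche reduction (NaBH4, CeCl3·7H2O, MeOH, −78 °C) should attack from the ring periphery; if it gives the 2S alcohol, 2-epi-28 F10, Mitsunobu reaction with chloroacetic acid (PPh3, diisopropyl azodicarboxylate, THF, 0 °C) inverts C2 to the (2R)-chloroacetate F11. Thiourea with NaHCO3 in ethanol cleaves the chloroacetate selectively in the presence of the enoate and the lactone, which gives 28.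

Further compounds
F1 | step 15 | 2-oxo-9β-(triethylsilyloxy)-5βH-eudesma-3,11(13)-dien-12,6α-olide | C[C@]12CC(=O)C=C(C)[C@H]1[C@H]3OC(=O)C(=C)[C@@H]3C[C@@H]2O[Si](CC)(CC)CC
F2 | step 15 | 2-(tert-butyldimethylsilyloxy)-9β-(triethylsilyloxy)-5βH-eudesma-1,3,11(13)-trien-12,6α-olide | C[C@]12C=C(O[Si](C)(C)C(C)(C)C)C=C(C)[C@H]1[C@H]3OC(=O)C(=C)[C@@H]3C[C@@H]2O[Si](CC)(CC)CC
F3 | step 15 | (1(10)Z,4E)-2-(tert-butyldimethylsilyloxy)-9β-(triethylsilyloxy)germacra-1(10),2,4,11(13)-tetraen-12,6α-olide | C=C1C(=O)O[C@@H]2/C=C(\C)/C=C(O[Si](C)(C)C(C)(C)C)\C=C(\C)[C@@H](O[Si](CC)(CC)CC)C[C@@H]12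
F4 | step 15 | (1(10)Z,4E)-9β-hydroxy-2-oxogermacra-1(10),4,11(13)-trien-12,6α-olide | C=C1C(=O)O[C@@H]2/C=C(\C)CC(=O)/C=C(/C)[C@@H](O)C[C@@H]12
F5 | step 2 | ent-4 | C[C@@]12CC(O[Si](C(C)C)(C(C)C)C(C)C)=C[C@H](C)[C@@H]1C(=O)C(OC)=CC2=O
F6 | step 2 | ent-5 (C7 epimers) | C[C@@]12CC(O[Si](C(C)C)(C(C)C)C(C)C)=C[C@H](C)[C@@H]1C(=O)C(OC)CC2=O
F7 | step 2 | ent-6 (C7 epimers) | C[C@@]12CC(O[Si](C(C)C)(C(C)C)C(C)C)=C[C@H](C)[C@@H]1[C@H](O)C(OC)CC2=O
F8 | step 2 | ent-7 | C[C@@]12CC(O[Si](C(C)C)(C(C)C)C(C)C)=C[C@H](C)[C@@H]1[C@H](O)C=CC2=O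
F9 | step 2 | ent-7 acetate | C[C@@]12CC(O[Si](C(C)C)(C(C)C)C(C)C)=C[C@H](C)[C@@H]1[C@H](OC(C)=O)C=CC2=O
F10 | step 17 | 2-epi-28, the (2S)-alcohol | C=C1C(=O)O[C@@H]2/C=C(\C)C[C@H](O)/C=C(/C)[C@@H](OC(=O)/C(=C\C)CO[Si](C)(C)C(C)(C)C)C[C@@H]12
F11 | step 17 | (2R)-chloroacetate of 28 | C=C1C(=O)O[C@@H]2/C=C(\C)C[C@@H](OC(=O)CCl)/C=C(/C)[C@@H](OC(=O)/C(=C\C)CO[Si](C)(C)C(C)(C)C)C[C@@H]12
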